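**Plan**

- Retrosynthetic cuts, in order: the C7–O ester bond; the C7 oxygen (back to an allylic CH2); C4–C5 (reductive aldol that closes the cyclopentane); C3=C4 (cross-metathesis with methyl vinyl ketone); finally C6–C7, with C9–O re-joined.
- Enabling feature: in the seven-membered ring, C5 (ketone level) lies next to quaternary C1 and three bonds (via C6, C7) from the cis C8=C9 alkene. That is a cyclohept-4-enone, the [3,3] product of a 2-methylidene-5-isopropenyl-oxolane.
- Forward order: chiral-pool γ-lactone → α-methylation and α-allylation → lactone methylenation → Claisen ring expansion (seven-membered ring) → cross-metathesis → reductive aldol (five-membered ring) → isopropyl → C7 oxygenation → veratroate.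
- Stereochemistry: the lactone C–O stereocentre (future C9, from the L-glutamic acid series) steers the allylation that fixes C1 and is then erased in the ring expansion. C1 enforces the cis ring fusion at C5, and the chelated aldol places the C4 substituent cis to C5–OH. The C5 hydroxyl directs hydride to C7 to give the anti diol.

Key step: step 6

Remark: atoms are numbered C1 (quaternary methyl carbon), C2, C3, C4 (isopropyl carbon), C5 (carbinol), C6, C7 (ester carbon), C8(Me)=C9, C10; the SMILES is read as (1R,4R,5S,7R), i.e. C1-methyl, C5-OH and C4-isopropyl on one face of a cis-fused bicycle and the C7 oxygen on the other.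

**Route**

Step 1
Reactants: 1 (S)-5-oxotetrahydrofuran-2-carboxylic acid
Product: 3 (S)-5-acetyldihydrofuran-2(3H)-one, via acid chloride 2 (not isolated)
Conditions: (COCl)2, DMF (cat.), CH2Cl2, 0 °C to rt; evaporate; MeMgBr (1.0 equiv, slow addition), CuI (5 mol %), THF, −78 °C
Reagents that add atoms: oxalyl chloride ClC(=O)C(Cl)=O (chlorine of 2); methylmagnesium bromide C[Mg]Br
Why: Chlorination of the acid followed by copper-catalysed Grignard acylation, which at −78 °C should stop at the methyl ketone and leave the lactone carbonyl alone; the stereocentre comes from the chiral pool and is not involved.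

Step 2
Reactants: 3 (S)-5-acetyldihydrofuran-2(3H)-one
Product: 4 (S)-5-(prop-1-en-2-yl)dihydrofuran-2(3H)-one
Conditions: Zn, CH2Br2, TiCl4, THF, 0 °C (reagent pre-formed); then 3, CH2Cl2, 0 °C to rt
Reagents that add atoms: dibromomethane BrCBr
Why: Lombardo methylenation; the non-basic zinc–titanium methylene reagent should convert the ketone into the isopropenyl group without enolising the adjacent oxygen-bearing stereocentre, and it does not attack lactones.

Step 3
Reactants: 4 (S)-5-(prop-1-en-2-yl)dihydrofuran-2(3H)-one
Product: 6 (5S)-3-methyl-5-(prop-1-en-2-yl)dihydrofuran-2(3H)-one as C3 epimers, via lithium enolate 5 (not isolated)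
Conditions: LDA (commercial solution, 1.05 equiv), THF, −78 °C; MeI, −78 to −40 °C
Reagents that add atoms: lithium diisopropylamide CC(C)N([Li])C(C)C (lithium of 5); iodomethane CI
Why: Alkylation of a γ-butyrolactone lithium enolate; the new C3 centre need not be controlled because it becomes trigonal again in step 4.

Step 4
Reactants: 6 (5S)-3-methyl-5-(prop-1-en-2-yl)dihydrofuran-2(3H)-one; 7 allyl bromide
Product: 9 (3R,5S)-3-methyl-3-(prop-2-en-1-yl)-5-(prop-1-en-2-yl)dihydrofuran-2(3H)-one, via lithium enolate 8 (not isolated)
Conditions: LDA (1.1 equiv), THF, −78 °C; DMPU, 7, −78 to −20 °C; chromatographic removal of the minor C3 epimer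
Reagents that add atoms: lithium diisopropylamide CC(C)N([Li])C(C)C (lithium of 8)
Why: Second enolate alkylation creating the quaternary centre; the electrophile should approach the planar enolate from the face opposite the C5 isopropenyl group (1,3-induction typical of γ-substituted butyrolactone enolates), so allyl ends trans to isopropenyl, which is the 3R configuration needed for C1. The minor cis isomer would lead to the antipode after step 6 and is therefore removed here.

Step 5
Reactants: 9 (3R,5S)-3-methyl-3-(prop-2-en-1-yl)-5-(prop-1-en-2-yl)dihydrofuran-2(3H)-one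
Product: 10 (3R,5S)-3-methyl-2-methylidene-3-(prop-2-en-1-yl)-5-(prop-1-en-2-yl)oxolane
Conditions: Cp2TiMe2 (2.5 equiv), PhMe, 70 °C, dark; filtration through Et3N-deactivated basic Al2O3
Reagents that add atoms: dimethyltitanocene C[Ti](C)(C1C=CC=C1)C1C=CC=C1
Why: Petasis methylenation (Cp2Ti=CH2 generated thermally) turns lactone carbonyls into exocyclic enol ethers without acid, tolerates isolated alkenes and hindered α-quaternary lactones; the product cannot isomerise to an endocyclic enol ether because C3 bears no hydrogen.

Step 6
Reactants: 10 (3R,5S)-3-methyl-2-methylidene-3-(prop-2-en-1-yl)-5-(prop-1-en-2-yl)oxolane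
Product: 11 (R)-2,5-dimethyl-2-(prop-2-en-1-yl)cyclohept-4-en-1-one
Conditions: PhMe (0.05 M, degassed), BHT (cat.), base-washed sealed tube, 180 °C
Reagents that add atoms: none
Why: Thermal Claisen ([3,3] sigmatropic) rearrangement of the allyl vinyl ether held inside 10: the exocyclic methylidene carbon (future C6) bonds to the terminal carbon of the isopropenyl group (future C7) while the ring C–O bond at the isopropenyl-bearing carbon (future C9) breaks, so the former lactone carbon becomes the C5 ketone. The closest known reaction type is the thermal ring expansion of 2-methylidene-5-vinyl-oxolanes to cyclohept-4-enones. The seven-membered carbocycle is closed by this concerted two-carbon ring expansion through a boat-like six-centre transition state with the isopropenyl group pseudo-axial over the enol ether, not by a polar exo or endo cyclisation. No stereocentre is formed: C9 becomes trigonal, the tether allows only the cis C8=C9 alkene, and the quaternary centre (3R in 10, future C1) takes no part and appears as (R) in 11. The step needs periselectivity over the Cope shift of the 1,5-diene made up of the enol ether and the allyl group, and it needs the exocyclic enol ether to survive heating. The Claisen path ends in a carbonyl group and is expected to have the lower barrier than the all-carbon Cope shift, so the lowest temperature that gives conversion is used; the hydrogen-free C3 of 10 prevents migration of the enol ether double bond into the ring, and base-washed glass with a radical inhibitor should guard against hydrolysis and polymerisation.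

Step 7
Reactants: 11 (R)-2,5-dimethyl-2-(prop-2-en-1-yl)cyclohept-4-en-1-one; 12 but-3-en-2-one (methyl vinyl ketone)
Product: 13 (R,E)-2,5-dimethyl-2-(4-oxopent-2-en-1-yl)cyclohept-4-en-1-one
Conditions: 12 (5 equiv), second-generation Hoveyda–Grubbs catalyst RuCl2(H2IMes)(=CH-C6H4-2-OiPr) (5 mol %), CH2Cl2, 40 °C
Reagents that add atoms: none
Why: Olefin cross-metathesis of the terminal allyl alkene with an excess of the electron-poor partner should give the E-enone, while the trisubstituted ring alkene is too hindered to take part.

Step 8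
Reactants: 13 (R,E)-2,5-dimethyl-2-(4-oxopent-2-en-1-yl)cyclohept-4-en-1-one
Product: 14 1-[(1S,3aR,8aS)-8a-hydroxy-3a,6-dimethyl-1,2,3,3a,4,7,8,8a-octahydroazulen-1-yl]ethan-1-one (1R,4S,5S in the numbering of the remark; acetyl, hydroxyl and C1-methyl on one face)
Conditions: [(Ph3P)CuH]6 (0.35 equiv, about 2 hydride equiv), PhMe, −40 to 0 °C; aq NH4Cl
Reagents that add atoms: none
Why: Copper hydride reductive aldol cyclisation; conjugate hydride transfer gives the C4 copper enolate, which closes the cyclopentane on the C5 ketone (5-(enolexo)-exo-trig). The two-carbon tether from C1 forces attack on the carbonyl face it occupies, giving the cis-fused ring with C5–OH on the side of the C1 methyl, and the copper-chelated six-membered transition state places the acetyl group cis to the new hydroxyl (4S,5S).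

Step 9
Reactants: 14 the hydroxy ketone of step 8
Product: 15 (3R,3aS,8aR)-6,8a-dimethyl-3-(prop-1-en-2-yl)-2,3,4,5,8,8a-hexahydroazulen-3a(1H)-ol
Conditions: Zn, CH2Br2, TiCl4, THF, 0 °C (pre-formed, excess); then 14, CH2Cl2, 0 °C to rt
Reagents that add atoms: dibromomethane BrCBr
Why: Lombardo methylenation, chosen because it is non-basic: the tertiary β-hydroxy ketone should neither undergo retro-aldol cleavage nor epimerise at C4 as it could with a phosphorus ylide, and the free hydroxyl is tolerated by excess reagent.

Step 10
Reactants: 15 the isopropenyl carbinol of step 9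
Product: 16 (3R,3aS,8aR)-6,8a-dimethyl-3-(propan-2-yl)-2,3,4,5,8,8a-hexahydroazulen-3a(1H)-ol
Conditions: H2 (1 atm), RhCl(PPh3)3 (10 mol %), PhH/EtOH, rt
Reagents that add atoms: none
Why: Homogeneous hydrogenation with Wilkinson's catalyst discriminates by substitution; the 1,1-disubstituted isopropenyl alkene should be reduced while the trisubstituted ring alkene C8=C9 is left, and no stereocentre is formed.

Step 11
Reactants: 16 the isopropyl carbinol of step 10
Product: 17 (3R,3aS,8aR)-6,8a-dimethyl-3-(propan-2-yl)-2,3,4,5,8,8a-hexahydroazulene-3a,5(1H)-diol as C7 epimers (C7 = azulene C5)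
Conditions: SeO2 (0.3 equiv), t-BuOOH (3 equiv), CH2Cl2, rt
Reagents that add atoms: selenium dioxide O=[Se]=O; tert-butyl hydroperoxide CC(C)(C)OO
Why: Selenium dioxide allylic oxidation (ene reaction, then [2,3] sigmatropic shift) functionalises the ring CH2 attached to the more substituted alkene carbon, here C7 next to C8, and returns the double bond to C8=C9. C10 at the less substituted terminus is not addressed by this mechanism, and the C7 configuration is left open because it is set in step 13.

Step 12
Reactants: 17 the C7 allylic alcohols of step 11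
Product: 18 (3R,3aS,8aR)-3a-hydroxy-6,8a-dimethyl-3-(propan-2-yl)-2,3,3a,4,8,8a-hexahydroazulen-5(1H)-one
Conditions: MnO2 (activated, 20 equiv), CH2Cl2, rt
Reagents that add atoms: none
Why: MnO2 oxidises the allylic secondary alcohol (both epimers, together with any enone already formed in step 11) and leaves the tertiary C5 hydroxyl alone.

Step 13
Reactants: 18 the hydroxy enone of step 12
Product: 19 (3R,3aS,5R,8aR)-6,8a-dimethyl-3-(propan-2-yl)-2,3,4,5,8,8a-hexahydroazulene-3a,5(1H)-diol (1R,4R,5S,7R in the numbering of the remark)
Conditions: Me4NBH(OAc)3 (5 equiv), MeCN/AcOH (1:1), −30 °C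
Reagents that add atoms: none
Why: Hydroxyl-directed reduction (Evans–Saksena); the C5 hydroxyl binds boron and hydride is delivered intramolecularly to the face of the C7 carbonyl on which C5–O lies, which should give the 1,3-anti diol (7R), and the acetoxyborohydride reduces the enone only in the 1,2 sense.

Step 14
Reactants: 19 the anti diol of step 13; 20 3,4-dimethoxybenzoyl chloride
Product: 21 (3R,3aS,5R,8aR)-3a-hydroxy-6,8a-dimethyl-3-(propan-2-yl)-1,2,3,3a,4,5,8,8a-octahydroazulen-5-yl 3,4-dimethoxybenzoate (target)
Conditions: 20 (1.2 equiv), Et3N, DMAP (cat.), CH2Cl2, 0 °C to rt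
Reagents that add atoms: none
Why: DMAP-catalysed acylation with the acid chloride should esterify the secondary allylic C7 hydroxyl, while the hindered tertiary C5 hydroxyl stays free.

**Compound list**

1 | (S)-5-oxotetrahydrofuran-2-carboxylic acid | OC(=O)[C@@H]1CCC(=O)O1 | starting material
2 | (S)-5-oxotetrahydrofuran-2-carbonyl chloride | ClC(=O)[C@@H]1CCC(=O)O1 | intermediate
3 | (S)-5-acetyldihydrofuran-2(3H)-one | CC(=O)[C@@H]1CCC(=O)O1 | intermediate
4 | (S)-5-(prop-1-en-2-yl)dihydrofuran-2(3H)-one | C=C(C)[C@@H]1CCC(=O)O1 | intermediate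
5 | lithium (S)-5-(prop-1-en-2-yl)-4,5-dihydrofuran-2-olate | [Li]OC1=CC[C@@H](C(C)=C)O1 | intermediate
6 | (5S)-3-methyl-5-(prop-1-en-2-yl)dihydrofuran-2(3H)-one, C3 epimers | CC1C[C@@H](C(C)=C)OC1=O | intermediate
7 | allyl bromide | C=CCBr | starting material
8 | lithium (S)-3-methyl-5-(prop-1-en-2-yl)-4,5-dihydrofuran-2-olate | [Li]OC1=C(C)C[C@@H](C(C)=C)O1 | intermediate
9 | (3R,5S)-3-methyl-3-(prop-2-en-1-yl)-5-(prop-1-en-2-yl)dihydrofuran-2(3H)-one | C=CC[C@]1(C)C[C@@H](C(C)=C)OC1=O | intermediate
10 | (3R,5S)-3-methyl-2-methylidene-3-(prop-2-en-1-yl)-5-(prop-1-en-2-yl)oxolane | C=CC[C@]1(C)C[C@@H](C(C)=C)OC1=C | intermediate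
11 | (R)-2,5-dimethyl-2-(prop-2-en-1-yl)cyclohept-4-en-1-one | C=CC[C@]1(C)CC=C(C)CCC1=O | intermediate
12 | but-3-en-2-one | C=CC(C)=O | starting material
13 | (R,E)-2,5-dimethyl-2-(4-oxopent-2-en-1-yl)cyclohept-4-en-1-one | CC(=O)/C=C/C[C@]1(C)CC=C(C)CCC1=O | intermediate
14 | 1-[(1S,3aR,8aS)-8a-hydroxy-3a,6-dimethyl-1,2,3,3a,4,7,8,8a-octahydroazulen-1-yl]ethan-1-one | C1C[C@]2(O)[C@@H](C(C)=O)CC[C@]2(C)CC=C1C | intermediate
15 | (3R,3aS,8aR)-6,8a-dimethyl-3-(prop-1-en-2-yl)-2,3,4,5,8,8a-hexahydroazulen-3a(1H)-ol | C1C[C@]2(O)[C@@H](C(C)=C)CC[C@]2(C)CC=C1C | intermediate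
16 | (3R,3aS,8aR)-6,8a-dimethyl-3-(propan-2-yl)-2,3,4,5,8,8a-hexahydroazulen-3a(1H)-ol | C1C[C@]2(O)[C@@H](C(C)C)CC[C@]2(C)CC=C1C | intermediate
17 | (3R,3aS,8aR)-6,8a-dimethyl-3-(propan-2-yl)-2,3,4,5,8,8a-hexahydroazulene-3a,5(1H)-diol, C5 (azulene) epimers | OC1C[C@]2(O)[C@@H](C(C)C)CC[C@]2(C)CC=C1C | intermediate
18 | (3R,3aS,8aR)-3a-hydroxy-6,8a-dimethyl-3-(propan-2-yl)-2,3,3a,4,8,8a-hexahydroazulen-5(1H)-one | O=C1C[C@]2(O)[C@@H](C(C)C)CC[C@]2(C)CC=C1C | intermediate
19 | (3R,3aS,5R,8aR)-6,8a-dimethyl-3-(propan-2-yl)-2,3,4,5,8,8a-hexahydroazulene-3a,5(1H)-diol | O[C@@H]1C[C@]2(O)[C@@H](C(C)C)CC[C@]2(C)CC=C1C | intermediate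
20 | 3,4-dimethoxybenzoyl chloride | COc1ccc(C(Cl)=O)cc1OC | starting material
21 | (3R,3aS,5R,8aR)-3a-hydroxy-6,8a-dimethyl-3-(propan-2-yl)-1,2,3,3a,4,5,8,8a-octahydroazulen-5-yl 3,4-dimethoxybenzoate | COc1ccc(C(=O)O[C@@H]2C[C@]3(O)[C@@H](C(C)C)CC[C@]3(C)CC=C2C)cc1OC | target

**Step count and risks**

Total: 14 steps. Longest linear sequence: 14 steps (1 to 21).

Steps most likely to fail:

1. Step 6 (Claisen ring expansion). The temperature window may not separate the Claisen shift from the Cope shift of the enol ether/allyl 1,5-diene, which would destroy the quaternary centre, or the enol ether may hydrolyse or polymerise on prolonged heating. Fallback: postpone the allyl group so that no 1,5-diene is present. Setting out from 6, methylenation with Cp2TiMe2 (PhMe, 70 °C) should give the enol ether (5S)-3-methyl-2-methylidene-5-(prop-1-en-2-yl)oxolane F1. In base-washed glass at 180 °C this should undergo the same ring expansion to 2,5-dimethylcyclohept-4-en-1-one F2, whose C2 stereocentre is of no consequence. Soft enolisation (TMSCl, NaI, Et3N, MeCN) should give the more substituted silyl enol ether [(2,5-dimethylcyclohepta-1,4-dien-1-yl)oxy]trimethylsilane F3. Palladium-catalysed asymmetric allylation of the enolate released by fluoride (Pd2(dba)3, (S)-t-Bu-PHOX, diallyl carbonate, Bu4N[Ph3SiF2], THF, 25 °C) then installs the allyl group at the quaternary carbon; this ligand enantiomer is the one expected to give the required sense by analogy with 2-methylcycloalkanone enolates. The sequence comes back to the route at 11.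

2. Step 8 (reductive aldol). Conjugate reduction may occur without ring closure because the C5 ketone is neopentyl, the copper aldolate may revert by retro-aldol, or control at C4 may be poor. Fallback: separate enolate formation from C–C bond formation. Setting out from 13, 1,4-hydrosilylation (RhCl(PPh3)3 cat., Et3SiH, PhH, 50 °C) should give the regiodefined silyl enol ether (R)-2,5-dimethyl-2-[(Z)-4-(triethylsilyloxy)pent-3-en-1-yl]cyclohept-4-en-1-one F4. TiCl4 in CH2Cl2 at −78 °C then activates the C5 ketone for an intramolecular Mukaiyama aldol addition, which after aqueous work-up comes back to the route at 14. The ring fusion is again cis by the tether; should C4 form epimeric, equilibration through the enol is expected to favour the hydrogen-bonded cis acetyl/hydroxyl isomer.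

3. Step 11 (allylic oxidation). Attack may occur at the C8 methyl group instead of C7, the product may be over-oxidised, or conversion at the hindered alkene may be low. Fallback: install the C7 oxygen by carbonyl transposition instead of C–H oxidation. Setting out from 16, hydroboration–oxidation (BH3·THF; NaOH, H2O2) should place hydroxyl on the less substituted alkene carbon C9 and give (1R,4R,5S)-daucane-5,9-diol F5. Dess–Martin oxidation gives (1R,4R,5S)-5-hydroxydaucan-9-one F6. Dehydrogenation with IBX (DMSO, 70 °C) can only run towards C8–C7, because C1 on the other side of C10 carries no hydrogen, giving (1R,4R,5S)-5-hydroxydauc-7-en-9-one F7. Nucleophilic epoxidation (H2O2, NaOH, MeOH, 0 °C) gives (1R,4R,5S)-7,8-epoxy-5-hydroxydaucan-9-one F8. Wharton transposition (N2H4·H2O, AcOH, MeOH) then delivers the C7 allylic alcohol with the C8=C9 alkene, coming back to the route at 17 (one C7 epimer), which is carried on through steps 12 to 14.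

**Further compounds**

F1 | step 6 | (5S)-3-methyl-2-methylidene-5-(prop-1-en-2-yl)oxolane, C3 epimers | CC1C[C@@H](C(C)=C)OC1=C
F2 | step 6 | 2,5-dimethylcyclohept-4-en-1-one, both enantiomers | CC1CC=C(C)CCC1=O
F3 | step 6 | [(2,5-dimethylcyclohepta-1,4-dien-1-yl)oxy]trimethylsilane | CC1=C(O[Si](C)(C)C)CCC(C)=CC1
F4 | step 8 | (R)-2,5-dimethyl-2-[(Z)-4-(triethylsilyloxy)pent-3-en-1-yl]cyclohept-4-en-1-one | C/C(O[Si](CC)(CC)CC)=C/CC[C@]1(C)CC=C(C)CCC1=O
F5 | step 11 | (1R,4R,5S)-daucane-5,9-diol, C8 and C9 as formed | C1C[C@]2(O)[C@@H](C(C)C)CC[C@]2(C)CC(O)C1C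
F6 | step 11 | (1R,4R,5S)-5-hydroxydaucan-9-one, C8 epimers | C1C[C@]2(O)[C@@H](C(C)C)CC[C@]2(C)CC(=O)C1C
F7 | step 11 | (1R,4R,5S)-5-hydroxydauc-7-en-9-one | C=1C[C@]2(O)[C@@H](C(C)C)CC[C@]2(C)CC(=O)C=1C
F8 | step 11 | (1R,4R,5S)-7,8-epoxy-5-hydroxydaucan-9-one, epoxide face as formed | C12C[C@]3(O)[C@@H](C(C)C)CC[C@]3(C)CC(=O)C1(C)O2
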